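**Retrosynthetic overview**

1. Numbering: C1 is the quaternary carbinol and C7 its CH2OBz carbon. C2 and C5 are the ring CH–OBz carbons, C3=C4 the alkene, C6 the secondary carbinol. β is the ring face that carries C7; α is the face that carries the C1 oxygen.
2. Deciding feature: the oxygens on C2 and C5 stand 1,4 to each other on the same (β) face, on either side of C3=C4. This is what remains when the O–O bridge of a 2,3-dioxabicyclo[2.2.2]oct-5-ene is cut, so C2–O and C5–O are disconnected together to O2 and the diene C2=C3–C4=C5.
3. The diene, with C1 already in its final configuration, goes back to the enzymatic ipso,ortho-cis-dihydroxylation of benzoic acid. The carboxyl carbon becomes C7, and the C1/C6 cis-diol is tied into a dioxolane that closes the α face.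
4. C6 emerges α (cis to C1–OH) and is corrected last, through the C6 ketone and a hydride led in from the α face by the C1 hydroxyl.
5. Ring order: carbocycle (from the arene, step 1), dioxolane (step 2), 1,2-dioxane bridge (step 6). The bridge is cut in step 7 and the dioxolane in step 9.

Key step: step 6

Assumption: the blocked-mutant strain (or a recombinant host carrying the benzoate dioxygenase genes) is taken as an obtainable biocatalyst, so benzoic acid counts as the commercial starting material. Its diol is the (1S,2R) enantiomer, whose quaternary centre has the spatial arrangement required at C1 of the target.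

**Step 1**
Reactants: 1 benzoic acid; 2 dioxygen
Product: 3 (1S,2R)-1,2-dihydroxycyclohexa-3,5-diene-1-carboxylic acid (route numbering: C1–OH and C6–OH both α, CO2H = C7 on β)
Conditions: whole cells of Cupriavidus necator B9 (benzoate 1,2-dioxygenase active, diol dehydrogenase blocked), fructose, air, mineral-salts medium, pH 7, 30 °C; cell removal, HCl to pH 3 at 0 °C, EtOAc extraction
Reagents that add atoms: dioxygen, O=O
Why: Enzymatic arene cis-dihydroxylation by a Rieske-type dioxygenase puts both atoms of O2 on the ipso and ortho carbons from one face, and since the mutant cannot dehydrogenate the product the single-enantiomer diol should accumulate, which sets C1 (final) and C6 (to be inverted later).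

**Step 2**
Reactants: 3 diol acid; 4 2,2-dimethoxypropane
Product: 5 (3aS,7aR)-2,2-dimethyl-3a,7a-dihydro-1,3-benzodioxole-3a-carboxylic acid (C1/C6 acetonide on the α face, CO2H on β)
Conditions: Me2C(OMe)2, p-TsOH·H2O (cat.), acetone, 0 °C → rt, short contact; aqueous wash
Reagents that add atoms: 2,2-dimethoxypropane, COC(C)(C)OC
Why: Acid-catalysed transketalisation closes the five-membered dioxolane on the cis-diol faster than the diol dehydrates to an arene as long as the acid is catalytic and the contact short, and no stereocentre is touched.

**Step 3**
Reactants: 5 acetonide acid; 6 iodomethane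
Product: 7 methyl (3aS,7aR)-2,2-dimethyl-3a,7a-dihydro-1,3-benzodioxole-3a-carboxylate
Conditions: MeI, K2CO3, DMF, rt
Reagents that add atoms: iodomethane, CI
Why: SN2 O-alkylation of the carboxylate is acid-free, so the diene ketal is not at risk, and C1 is quaternary and cannot epimerise.

**Step 4**
Reactants: 7 methyl ester acetonide
Product: 8 [(3aR,7aR)-2,2-dimethyl-3a,7a-dihydro-1,3-benzodioxol-3a-yl]methanol (C7 now CH2OH, β)
Conditions: LiAlH4, Et2O, 0 °C; then H2O, 15% aq NaOH, H2O
Reagents that add atoms: none
Why: LiAlH4 ester reduction takes C7 to the primary alcohol, while the diene (not conjugated with the ester) and the ketal are inert to hydride.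

**Step 5**
Reactants: 8 primary alcohol; 9 benzoyl chloride
Product: 10 [(3aR,7aR)-2,2-dimethyl-3a,7a-dihydro-1,3-benzodioxol-3a-yl]methyl benzoate (diene C2=C3–C4=C5, acetonide α, CH2OBz β)
Conditions: BzCl, pyridine, 4-(dimethylamino)pyridine (cat.), CH2Cl2, 0 °C → rt
Reagents that add atoms: benzoyl chloride, O=C(Cl)c1ccccc1
Why: Nucleophile-catalysed acylation of the only free hydroxyl under basic conditions leaves the acid-sensitive diene ketal untouched.

**Step 6**
Reactants: 10 diene benzoate; 2 dioxygen
Product: 11 C2,C5-endoperoxide of 10: a 2,3-dioxabicyclo[2.2.2]oct-5-ene with the O–O bridge on the β face, the C1/C6 acetonide on the α face, CH2OBz on C1; route numbering (1R,2R,5S,6R)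
Conditions: O2 (bubbled), 5,10,15,20-tetraphenylporphyrin (cat.), visible light (white LED), CH2Cl2, −20 °C
Reagents that add atoms: dioxygen, O=O
Why: The excited porphyrin passes its triplet energy to 2, and the singlet oxygen so formed adds in a concerted, suprafacial [4+2] cycloaddition to the termini C2 and C5 of the ring-locked s-cis diene, leaving the new alkene at C3=C4. The closest known reaction type is the sensitised photooxygenation of cyclohexa-1,3-diene cis-diol acetonides to bicyclic endoperoxides, from which 10 differs only by its C1 substituent. The one new ring, the six-membered 1,2-dioxane C2–O–O–C5–C4=C3, closes by cycloaddition with both C–O bonds formed in the same event, so no separate cyclisation mode has to be met. C2 and C5 are set together: suprafacial addition forces the two oxygens cis, and the face is chosen by the cis-fused dioxolane, whose endo methyl lies under the α face and whose allylic C1 and C6 oxygens repel the incoming electrophile, so attack should come from the β face, which carries only C6–H and the rotatable C7 methylene. The step needs facial selectivity (β over α) and mode selectivity ([4+2] over the ene reaction at C6–H), the first secured by the ketal and the second by the planar s-cis geometry of the cyclohexadiene. Low temperature, exclusion of base and prompt use of 11 guard against Kornblum–DeLaMare opening and rearrangement to a bis-epoxide.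

**Step 7**
Reactants: 11 endoperoxide
Product: 12 ene-diol acetonide: C2–OH and C5–OH both β, C3=C4, C1/C6 acetonide α, CH2OBz on C1; route numbering (1S,2R,5S,6R)
Conditions: thiourea (2.2 equiv), MeOH, 0 °C → rt
Reagents that add atoms: none
Why: In the thiourea reduction of a bicyclic endoperoxide sulfur attacks only the weak O–O bond and the C2–O and C5–O bonds are never broken, so both carbinols stay β and the alkene, ketal and benzoate survive the neutral medium.

**Step 8**
Reactants: 12 ene-diol; 9 benzoyl chloride
Product: 13 tribenzoate acetonide: C2–OBz and C5–OBz β, C7–OBz, C1/C6 acetonide α; route numbering (1S,2R,5S,6R)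
Conditions: BzCl (3 equiv), pyridine, 4-(dimethylamino)pyridine (cat.), CH2Cl2, 0 °C → rt
Reagents that add atoms: benzoyl chloride, O=C(Cl)c1ccccc1
Why: Nucleophile-catalysed esterification acylates both secondary allylic hydroxyls (the hindered C2–OH included) with retention, and a C7-to-C2 benzoyl shift in 12 would be harmless because all three positions end as benzoates.

**Step 9**
Reactants: 13 tribenzoate acetonide
Product: 14 [(1R,2R,5S,6R)-2,5-bis(benzoyloxy)-1,6-dihydroxycyclohex-3-en-1-yl]methyl benzoate (C6 epimer of the target: C1–OH and C6–OH both α)
Conditions: CF3CO2H/H2O (9:1), CH2Cl2, 0 °C → rt; evaporation with toluene, no basic wash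
Reagents that add atoms: none
Why: Acid hydrolysis of the isopropylidene ketal breaks bonds only at the ketal carbon, so the C1–O and C6–O bonds and their configurations persist, and the acidic medium suppresses base-promoted benzoyl migration.

**Step 10**
Reactants: 14 cis-diol tribenzoate
Product: 15 [(1S,2R,5S)-2,5-bis(benzoyloxy)-1-hydroxy-6-oxocyclohex-3-en-1-yl]methyl benzoate (C6 ketone)
Conditions: IBX (2-iodoxybenzoic acid, 1.5 equiv), DMSO, rt; H2O/EtOAc, filtration; crude ketone used at once
Reagents that add atoms: none
Why: IBX oxidation of a 1,2-diol stops at the α-ketol without C–C cleavage, only the secondary C6 carbinol can be dehydrogenated, and the base-free medium should keep the acidic C5–H (α to the ketone and allylic) from enolising, so C1, C2 and C5 are kept.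

**Step 11**
Reactants: 15 ketone
Product: 16 [(1R,2R,5S,6S)-2,5-bis(benzoyloxy)-1,6-dihydroxycyclohex-3-en-1-yl]methyl benzoate (target: C1–OH α; C7, C2–OBz, C5–OBz and C6–OH β)
Conditions: Me4NBH(OAc)3 (5 equiv), MeCN/AcOH (1:1), −30 → 0 °C; aq NH4Cl work-up
Reagents that add atoms: none
Why: In this Saksena–Evans hydroxyl-directed reduction, exchange of an acetate on boron for the C1 hydroxyl ties the hydride to the α face, which is also the less crowded one (C7, C2–OBz and C5–OBz all lie β), so H should enter C6 from α and the new hydroxyl should stand β, trans to C1–OH and cis to C5–OBz, while the acidic medium holds the benzoates in place.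

**Compound list**

1 | benzoic acid | OC(=O)c1ccccc1 | starting material
2 | dioxygen | O=O | starting material
3 | (1S,2R)-1,2-dihydroxycyclohexa-3,5-diene-1-carboxylic acid | OC(=O)[C@]1(O)C=CC=C[C@H]1O | intermediate
4 | 2,2-dimethoxypropane | COC(C)(C)OC | starting material
5 | (3aS,7aR)-2,2-dimethyl-3a,7a-dihydro-1,3-benzodioxole-3a-carboxylic acid | OC(=O)[C@@]12OC(C)(C)O[C@@H]1C=CC=C2 | intermediate
6 | iodomethane | CI | starting material
7 | methyl (3aS,7aR)-2,2-dimethyl-3a,7a-dihydro-1,3-benzodioxole-3a-carboxylate | COC(=O)[C@@]12OC(C)(C)O[C@@H]1C=CC=C2 | intermediate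
8 | [(3aR,7aR)-2,2-dimethyl-3a,7a-dihydro-1,3-benzodioxol-3a-yl]methanol | OC[C@@]12OC(C)(C)O[C@@H]1C=CC=C2 | intermediate
9 | benzoyl chloride | O=C(Cl)c1ccccc1 | starting material
10 | [(3aR,7aR)-2,2-dimethyl-3a,7a-dihydro-1,3-benzodioxol-3a-yl]methyl benzoate (key-step precursor) | O=C(OC[C@@]12OC(C)(C)O[C@@H]1C=CC=C2)c1ccccc1 | intermediate
11 | C2,C5-endoperoxide of 10, O–O bridge β, acetonide α (key-step product) | O=C(OC[C@@]12OC(C)(C)O[C@@H]1[C@@H]3C=C[C@H]2OO3)c1ccccc1 | intermediate
12 | 2β,5β-ene-diol acetonide C7-benzoate | O=C(OC[C@@]12OC(C)(C)O[C@@H]1[C@@H](O)C=C[C@H]2O)c1ccccc1 | intermediate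
13 | 2β,5β,7-tribenzoate C1/C6-acetonide | O=C(OC[C@@]12OC(C)(C)O[C@@H]1[C@@H](OC(=O)c3ccccc3)C=C[C@H]2OC(=O)c4ccccc4)c5ccccc5 | intermediate
14 | [(1R,2R,5S,6R)-2,5-bis(benzoyloxy)-1,6-dihydroxycyclohex-3-en-1-yl]methyl benzoate | O=C(OC[C@]1(O)[C@H](OC(=O)c2ccccc2)C=C[C@H](OC(=O)c2ccccc2)[C@H]1O)c1ccccc1 | intermediate
15 | [(1S,2R,5S)-2,5-bis(benzoyloxy)-1-hydroxy-6-oxocyclohex-3-en-1-yl]methyl benzoate | O=C(OC[C@]1(O)[C@H](OC(=O)c2ccccc2)C=C[C@H](OC(=O)c2ccccc2)C1=O)c1ccccc1 | intermediate
16 | [(1R,2R,5S,6S)-2,5-bis(benzoyloxy)-1,6-dihydroxycyclohex-3-en-1-yl]methyl benzoate | O=C(OC[C@]1(O)[C@H](OC(=O)c2ccccc2)C=C[C@H](OC(=O)c2ccccc2)[C@@H]1O)c1ccccc1 | target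

Total step count: 11. Longest linear sequence: 11 steps (1 → 16).

**Steps most likely to fail**

First, step 10.
- **Risk:** the iodine oxidant may cleave the C1–C6 glycol bond. The new ketone may also enolise towards C5, lose the C2 benzoate in a vinylogous elimination and drift towards aromatisation.
- **Fallback:** avoid the ketone altogether with a Lattrell–Dax inversion that sets out from 14.
- **Sequence:** Tf2O and pyridine in CH2Cl2 at −20 °C should sulfonylate only the secondary hydroxyl and give the C6 α-triflate F3. Bu4NNO2 in MeCN at rt to 50 °C should then displace it through oxygen from the β face to give the C6 β-nitrite ester F4. This ester loses its nitroso group on aqueous work-up, and the fallback comes back to the route at 16.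
- **Assessment:** the C5 benzoate next to the leaving group is the kind of neighbouring ester known to help this inversion. The neopentyl character of C6 is its weak point.

Second, step 6.
- **Risk:** the β face is not empty, since it carries the C7 methylene with its benzoate. Facial selectivity may therefore erode, and the ene reaction at C6–H or rearrangement of the peroxide may compete.
- **Fallback:** change the control element by running the cycloaddition on the free alcohol, setting out from 8. The β-oriented CH2OH group is smaller and can steer singlet oxygen to its own face by hydrogen bonding, which is the known hydroxyl-directing effect in photooxygenation. Sterics and attraction then point the same way.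
- **Sequence:** photooxygenation of 8 in CH2Cl2 should give the hydroxymethyl endoperoxide F1, and thiourea in MeOH the acetonide triol F2. Exhaustive benzoylation (BzCl, pyridine, 4-(dimethylamino)pyridine) of its three hydroxyls comes back to the route at 13.

Third, step 11.
- **Risk:** ligand exchange at the hindered tertiary C1–OH may be slow, so the reduction could stall or run undirected with poorer facial selectivity. The C5 benzoate could also migrate to the new cis C6–OH if the pH rises.
- **Fallback:** hand stereocontrol to a chiral catalyst with a Corey–Bakshi–Shibata reduction that sets out from 15.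
- **Sequence:** (R)-1-methyl-3,3-diphenyltetrahydro-1H,3H-pyrrolo[1,2-c][1,3,2]oxazaborole and BH3·SMe2 are used in THF at −20 °C. With C1 as the large and C5 as the small flank, this enantiomer of the catalyst should deliver hydride to the α face, and the fallback comes back to the route at 16 without any new compound.
- **Recycling:** any 14 formed by β attack can be returned to step 10.

**Further compounds**

F1 | step 6 | hydroxymethyl endoperoxide (O–O bridge β, acetonide α, free C7–OH) | OC[C@@]12OC(C)(C)O[C@@H]1[C@@H]3C=C[C@H]2OO3
F2 | step 6 | acetonide triol (C2–OH and C5–OH β, C7–OH, acetonide α) | OC[C@@]12OC(C)(C)O[C@@H]1[C@@H](O)C=C[C@H]2O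
F3 | step 10 | C6 α-triflate of 14 | O=C(OC[C@]1(O)[C@H](OC(=O)c2ccccc2)C=C[C@H](OC(=O)c2ccccc2)[C@H]1OS(=O)(=O)C(F)(F)F)c1ccccc1
F4 | step 10 | C6 β-nitrite ester of 16 | O=C(OC[C@]1(O)[C@H](OC(=O)c2ccccc2)C=C[C@H](OC(=O)c2ccccc2)[C@@H]1ON=O)c1ccccc1
F0 | step 11 | none | none
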